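## The problem

Target 21 is an isoflavone: ring C is a γ-pyrone carrying the 4-hydroxyphenyl ring B at C3, and ring A is a fully differentiated phloroglucinol. Ring A has O1 on C8a, hydroxyls on C5 and C7, carbon substituents on C4a and C6, and a single hydrogen on C8.

- **Regiochemistry.** The C5 side chain must sit on C6, between the two hydroxyls, and not on C8. Both carbons are activated by the same oxygens. Alkylation or sigmatropic shifts on an intact isoflavone must therefore tell C6 from C8, and closure of ring C on a pre-alkylated phloroglucinol must tell the 5-oxygen from the 8a-oxygen.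
- **Side-chain geometry.** The side chain is an (E)-trisubstituted allylic alcohol. The molecule has no stereocentre, so nothing in the ring system can control this geometry. It has to come in with a building block or be set by a stereoselective reaction.
- **Sensitivity.** An electron-rich resorcinol with free ortho hydroxyls next to an allylic alkene does not tolerate acid (addition of O5 or O7 across the alkene, ionisation of the allylic alcohol) or oxidants. The last steps must be neutral and the final deprotection mild.
- **The feature that makes the key step possible.** The sequence C5(OH)–C6(alkyl)–C7(O)–C8(H) is the 1-hydroxy-2-alkyl-3-oxy-4-H pattern that a vinylketene/ynol ether benzannulation writes into a new benzene ring. The two remaining ring A carbons, C4a and C8a, are the C3=C2 double bond of a γ-pyrone (ring C). That pyrone is available as comenic acid 8: its carboxyl carbon becomes C5 and its 5-hydroxyl is the handle for ring B.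

## Retrosynthesis

**21 ⇐ 20.** The three O–Si bonds are cut. All hydroxyl protection is chosen as silyl (7-O-TIPS from the ynol ether, 4'-O-TBS from the boronic acid, side-chain O-TBS), so one buffered fluoride step ends the synthesis. Acid, oxidant and hydrogenation are avoided on the finished hydroxyprenyl resorcinol.

**20 ⇐ 15 + 7 (key step).** Ring A is cut at C4a–C5, C5–C6, C7–C8 and C8–C8a. The neighbouring cut, C6–C1'' on an intact isoflavone, leaves the C6/C8 choice to substrate bias. Here the position of every substituent follows from the mechanism: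

- the carbonyl carbon of diazo ketone 15 becomes C5 with its hydroxyl;
- the two alkyne carbons of siloxyalkyne 7 become C6 (with the side chain) and C7 (with the silyloxy group);
- the diazo carbon becomes C8–H;
- the pyrone C2=C3 bond becomes C8a=C4a.

The precursors are a monocyclic pyrone and an open-chain enyne; the product is the complete, fully substituted isoflavone skeleton. The forward reaction must run a Wolff rearrangement, a regioselective (2+2) cycloaddition, a 4π ring opening, a 6π ring closure and a tautomerisation in one operation (intermediates 16–19).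

**7 ⇐ 4 ⇐ 3 ⇐ 2 ⇐ 1.** The C(sp)–O bond of 7 is cut first: oxidation of the lithium acetylide 5 of enyne 4 gives ynolate 6, which is O-silylated. This is preferred over ester homologation because the corresponding ester would be β,γ-unsaturated and prone to enolisation. Enyne 4 is cut at the C(sp)–C(sp3) bond to allylic chloride 3 and an ethynyl nucleophile. Chloride 3 comes via alcohol 2 from isoprene monoxide 1 by an SN2' opening. That opening is the only step that has to set the E alkene, and it does so on a five-carbon compound that can be purified.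

**15 ⇐ 13 ⇐ 12 ⇐ 10 + 11 ⇐ 9 ⇐ 8.** The diazo ketone is cut between the carbonyl and diazo carbons (acid 13, through chloride 14, plus a diazomethane equivalent). The aryl–pyrone bond of 12, the future C3–C1' bond, is cut to vinyl triflate 10 and boronic acid 11. This places ring B before ring A exists and avoids any late C3 functionalisation of a chromone. Triflate 10 comes from comenic acid 8 through ester 9.

## Roads not taken

**Alternative 1:** (the most obvious) Cut C6–C1'' and the side-chain C–O bond. The intact genistein nucleus is prenylated to wighteone A1, by direct C-alkylation or by O-prenylation and sigmatropic shift. The (E)-methyl group is then oxidised with SeO2 to enal A2, which is reduced.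
- C6 and C8 are activated by the same oxygens. Base-mediated C-prenylation gives C6, C8, double and O-alkylation together.
- A [3,3] shift from O5 puts a reversed (1,1-dimethylallyl) group on C6, and the following Cope shift carries a normal prenyl group on to C8. From O7 only reversed groups reach C6 or C8. The normal prenyl group at C6 is the one pattern sigmatropy does not deliver.
- SeO2 then has to oxidise one allylic methyl group in the presence of an oxidisable resorcinol, in a medium acidic enough to close the prenyl group onto O5 or O7.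
- Two selectivity problems fall late, on the most valuable intermediate. In the chosen plan both are settled by construction.

**Alternative 2:** Cut O1–C2 and C2–C3, so that ring C is made last. A 2-alkenylphloroglucinol A3 is acylated with 4-hydroxyphenylacetic acid to deoxybenzoin A4. C2 is then inserted with a formamide acetal or BF3·OEt2/DMF/MsCl.
- In A4 the two hydroxyls ortho to the ketone are not equivalent and nothing biases them strongly. Closure on the one next to the side chain gives the 8-substituted isomer A5; closure on the other gives the wanted 6-isomer.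
- The Lewis acids of both steps ionise the allylic oxygen and add the flanking hydroxyls across the alkene.
- The step count is similar, but the regiochemical problem is moved, not solved.

**Alternative 3:** Cut the C2''=C3'' double bond. The 5-O-allyl ether A6 of a 7,4'-protected genistein undergoes an ortho-Claisen shift, which can only go to C6, giving 6-allyl compound A7. Cross-metathesis with methacrolein using second-generation Hoveyda–Grubbs catalyst gives enal A8, followed by 1,2-reduction and deprotection.
- This is the strongest competitor, because it does fix C6.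
- It needs O5, the chelated and least nucleophilic hydroxyl, to be allylated after the other two are blocked. The blocking groups must survive carbonate base and about 200 °C, which points to acetal or benzyl ethers. Their removal (acid, hydrogenolysis) is what the finished side chain tolerates least.
- The ruthenium step runs on an ortho-allylphenol, a substrate class prone to olefin migration into conjugation with the ring.
- The E geometry rests on thermodynamic preference alone.
- The route is fully linear on the isoflavone. The chosen plan is convergent, brings the E alkene in from a C5 block, and makes ring A and both of its regiochemical decisions in one step.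

Key step: step 10

## Route

Assumptions: the side-chain alkene is E as encoded in the SMILES (CH2OH trans to the ring CH2), and the target has no stereocentre. Epoxide 1 is used as the racemate, since its stereocentre is destroyed in step 1.

Step 1
Reactants: 1 2-methyl-2-vinyloxirane (isoprene monoxide, racemic)
Product: 2 (2E)-4-chloro-2-methylbut-2-en-1-ol
Conditions: TiCl4 (1.05 equiv), CH2Cl2, −85 °C; H2O quench; chromatography to remove any Z isomer
Reagents that add atoms: titanium tetrachloride, Cl[Ti](Cl)(Cl)Cl
Why: Lewis acid-promoted SN2' opening of a vinyl epoxide, a known reaction of this epoxide; chloride is delivered to the vinyl terminus while the C–O bond ionises, and reaction through the s-trans conformer (vinyl terminus turned away from the ring CH2) places CH2Cl trans to CH2O, giving the E alkene.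

Step 2
Reactants: 2 (2E)-4-chloro-2-methylbut-2-en-1-ol
Product: 3 tert-butyl{[(2E)-4-chloro-2-methylbut-2-en-1-yl]oxy}dimethylsilane
Conditions: TBSCl, imidazole, CH2Cl2, 0 °C
Reagents that add atoms: tert-butyldimethylsilyl chloride, CC(C)(C)[Si](C)(C)Cl
Why: Standard silylation of a primary alcohol; a short reaction at 0 °C keeps the allylic chloride from alkylating imidazole.

Step 3
Reactants: 3 tert-butyl{[(2E)-4-chloro-2-methylbut-2-en-1-yl]oxy}dimethylsilane
Product: 4 tert-butyldimethyl{[(2E)-2-methylhex-2-en-5-yn-1-yl]oxy}silane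
Conditions: HC≡CMgBr (3 equiv), CuI (10 mol %), THF, 0 → 45 °C
Reagents that add atoms: ethynylmagnesium bromide, C#C[Mg]Br
Why: Copper-catalysed allylic substitution of a primary allylic chloride by an alkynyl Grignard reagent; coupling should occur at the unhindered α-carbon (the γ-carbon is fully substituted), giving the linear 1,4-enyne with the E geometry retained, and the excess of acetylide suppresses double alkylation.

Step 4
Reactants: 4 tert-butyldimethyl{[(2E)-2-methylhex-2-en-5-yn-1-yl]oxy}silane
Product: 7 tert-butyldimethyl{[(2E)-2-methyl-6-(triisopropylsilyloxy)hex-2-en-5-yn-1-yl]oxy}silane, via lithium acetylide 5 (not isolated), via lithium ynolate 6 (not isolated)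
Conditions: LiN(SiMe3)2, THF, −78 °C; t-BuOOLi (from t-BuOOH and LiN(SiMe3)2), −78 → 0 °C; i-Pr3SiOTf, −78 → 0 °C
Reagents that add atoms: tert-butyl hydroperoxide, CC(C)(C)OO (the ynol oxygen); triisopropylsilyl triflate, CC(C)[Si](OS(=O)(=O)C(F)(F)F)(C(C)C)C(C)C (the silyl group); lithium bis(trimethylsilyl)amide, [Li+].C[Si](C)(C)[N-][Si](C)(C)C (the lithium of 5 and 6 only)
Why: Oxidation of a lithium acetylide by lithium tert-butyl peroxide (electrophilic oxygen transfer) gives the ynolate, which the bulky, hard silyl triflate traps on oxygen; this is an established route from terminal alkynes to triisopropylsiloxyalkynes, and at −78 °C the amide base should remove only the acetylenic proton.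

Step 5
Reactants: 8 comenic acid (5-hydroxy-4-oxo-4H-pyran-2-carboxylic acid)
Product: 9 methyl 5-hydroxy-4-oxo-4H-pyran-2-carboxylate
Conditions: MeOH, H2SO4 (cat.), reflux
Reagents that add atoms: methanol, CO
Why: Fischer esterification; the enolic 5-hydroxyl is not affected.

Step 6
Reactants: 9 methyl 5-hydroxy-4-oxo-4H-pyran-2-carboxylate
Product: 10 methyl 4-oxo-5-{[(trifluoromethyl)sulfonyl]oxy}-4H-pyran-2-carboxylate
Conditions: Tf2O, pyridine, CH2Cl2, −20 → 0 °C
Reagents that add atoms: trifluoromethanesulfonic anhydride, O=S(=O)(OS(=O)(=O)C(F)(F)F)C(F)(F)F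
Why: O-sulfonylation of the acidic enolic hydroxyl of a 3-hydroxy-4-pyranone; it gives a vinyl triflate activated by the adjacent carbonyl.

Step 7
Reactants: 10 methyl 4-oxo-5-{[(trifluoromethyl)sulfonyl]oxy}-4H-pyran-2-carboxylate; 11 [4-(tert-butyldimethylsilyloxy)phenyl]boronic acid
Product: 12 methyl 5-[4-(tert-butyldimethylsilyloxy)phenyl]-4-oxo-4H-pyran-2-carboxylate
Conditions: Pd(PPh3)4 (5 mol %), K3PO4, 1,4-dioxane, 80 °C
Reagents that add atoms: none
Why: Suzuki–Miyaura coupling of an electron-poor α-triflyloxy enone (fast oxidative addition) with an arylboronic acid; phosphate in dioxane should spare the methyl ester and the aryl silyl ether.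

Step 8
Reactants: 12 methyl 5-[4-(tert-butyldimethylsilyloxy)phenyl]-4-oxo-4H-pyran-2-carboxylate
Product: 13 5-[4-(tert-butyldimethylsilyloxy)phenyl]-4-oxo-4H-pyran-2-carboxylic acid
Conditions: Me3SnOH (4 equiv), ClCH2CH2Cl, 70 °C; then dilute aq. HCl wash
Reagents that add atoms: trimethyltin hydroxide, C[Sn](C)(C)O
Why: Tin hydroxide-mediated hydrolysis of an activated methyl ester under nearly neutral conditions; it is chosen because hydroxide or alkoxide would also cleave the aryl silyl ether and could open the pyrone ring.

Step 9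
Reactants: 13 5-[4-(tert-butyldimethylsilyloxy)phenyl]-4-oxo-4H-pyran-2-carboxylic acid
Product: 15 5-[4-(tert-butyldimethylsilyloxy)phenyl]-2-(diazoacetyl)-4H-pyran-4-one, via acid chloride 14 (not isolated)
Conditions: Me2C=C(Cl)NMe2, CH2Cl2, 0 → 20 °C; then Me3SiCHN2 (2 equiv), THF/MeCN, 0 → 20 °C
Reagents that add atoms: trimethylsilyldiazomethane, C[Si](C)(C)C=[N+]=[N-] (the CHN2 unit); 1-chloro-N,N,2-trimethylprop-1-en-1-amine, CC(C)=C(Cl)N(C)C (the chlorine of 14 only)
Why: Neutral acid chloride formation with an α-chloroenamine, then C-acylation of trimethylsilyldiazomethane with loss of Me3SiCl (Arndt–Eistert-type diazo ketone synthesis); no acid is set free that could destroy the diazo ketone or the silyl ether.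

Step 10
Reactants: 15 5-[4-(tert-butyldimethylsilyloxy)phenyl]-2-(diazoacetyl)-4H-pyran-4-one; 7 tert-butyldimethyl{[(2E)-2-methyl-6-(triisopropylsilyloxy)hex-2-en-5-yn-1-yl]oxy}silane
Product: 20 3-[4-(tert-butyldimethylsilyloxy)phenyl]-6-[(2E)-4-(tert-butyldimethylsilyloxy)-3-methylbut-2-en-1-yl]-5-hydroxy-7-(triisopropylsilyloxy)-4H-chromen-4-one, via pyranonylketene 16 (not isolated), via vinylcyclobutenone 17 (not isolated), via dienylketene 18 (not isolated), via cyclohexadienone 19 (not isolated)
Conditions: 15 (1.0 equiv), 7 (1.3 equiv), CH2Cl2 (0.15 M, degassed), hν (365 nm), 20 °C; then toluene, 80 °C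
Reagents that add atoms: none
Why: Proposed new method: irradiation of 15 should trigger a Wolff rearrangement in which the pyranonyl group shifts from the carbonyl carbon to the diazo carbon, giving ketene 16, a vinylketene whose vinyl unit is the O1–C2=C3 enol ether bond of the γ-pyrone; the closest known reaction type is the photochemical Danheiser benzannulation of α,β-unsaturated and (hetero)aryl α-diazo ketones with siloxyalkynes, which has not been shown with a 4-pyranone as the ene partner. The four-membered ring of 17 closes by a regiospecific (2+2) cycloaddition: the nucleophilic β-carbon of 7 (the one carrying the side chain) bonds to the electrophilic ketene carbonyl carbon and the siloxy-bearing carbon bonds to the ketene CH. Reversible 4π electrocyclic opening of 17 (thermal or photochemical) gives dienylketene 18, and ring A closes by a thermal disrotatory 6π electrocyclisation of the ketene C=C, the C(OSi)=CH and the pyrone C2=C3 bonds, forming the C4a–C5 bond. Tautomerisation of 19, whose C4a–H lies between two carbonyls, then gives the aromatic, hydrogen-bonded 5-hydroxychromone 20. No new stereocentre remains, since the sp3 carbons of 17 and 19 are erased on the way to the arene and the E side-chain alkene is a spectator. The selectivity needed is regiochemical (side chain on C6, not C8) and is secured by the polarity of ketene and ynol ether alone; the 6π closure has a single terminus available, pyrone C3, the future C4a. Chemoselectivity rests on three points: the siloxyalkyne is far more nucleophilic toward the ketene than its own trisubstituted alkene or the pyrone, the new 5-hydroxyl is tied up in the hydrogen bond to C4=O and should acylate slowly, and irradiation at 365 nm excites the diazo ketone but not the short-wavelength rearrangements of 4-pyranones. The final warming in toluene should convert any remaining 17 into 20.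

Step 11
Reactants: 20 3-[4-(tert-butyldimethylsilyloxy)phenyl]-6-[(2E)-4-(tert-butyldimethylsilyloxy)-3-methylbut-2-en-1-yl]-5-hydroxy-7-(triisopropylsilyloxy)-4H-chromen-4-one
Product: 21 5,7-dihydroxy-6-[(2E)-4-hydroxy-3-methylbut-2-en-1-yl]-3-(4-hydroxyphenyl)-4H-chromen-4-one
Conditions: n-Bu4NF (4 equiv), AcOH (4 equiv), THF, 0 → 20 °C
Reagents that add atoms: none
Why: Fluoride-mediated cleavage of all three silyl ethers (two aryl, one primary allylic) in one operation; acetic acid buffers the phenoxides, so the product should meet neither strong base nor an acid that would close the side chain onto O5 or O7.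

## Compound list

1 | 2-methyl-2-vinyloxirane (isoprene monoxide, racemic) | CC1(C=C)CO1 | starting material
2 | (2E)-4-chloro-2-methylbut-2-en-1-ol | C/C(=C\CCl)CO | intermediate
3 | tert-butyl{[(2E)-4-chloro-2-methylbut-2-en-1-yl]oxy}dimethylsilane | C/C(=C\CCl)CO[Si](C)(C)C(C)(C)C | intermediate
4 | tert-butyldimethyl{[(2E)-2-methylhex-2-en-5-yn-1-yl]oxy}silane | C/C(=C\CC#C)CO[Si](C)(C)C(C)(C)C | intermediate
5 | lithium acetylide of 4 (not isolated) | C/C(=C\CC#[C-])CO[Si](C)(C)C(C)(C)C.[Li+] | intermediate
6 | lithium (4E)-6-(tert-butyldimethylsilyloxy)-5-methylhex-4-en-1-yn-1-olate (ynolate, not isolated) | C/C(=C\CC#C[O-])CO[Si](C)(C)C(C)(C)C.[Li+] | intermediate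
7 | tert-butyldimethyl{[(2E)-2-methyl-6-(triisopropylsilyloxy)hex-2-en-5-yn-1-yl]oxy}silane | C/C(=C\CC#CO[Si](C(C)C)(C(C)C)C(C)C)CO[Si](C)(C)C(C)(C)C | intermediate
8 | comenic acid (5-hydroxy-4-oxo-4H-pyran-2-carboxylic acid) | O=C(O)c1cc(=O)c(O)co1 | starting material
9 | methyl 5-hydroxy-4-oxo-4H-pyran-2-carboxylate | COC(=O)c1cc(=O)c(O)co1 | intermediate
10 | methyl 4-oxo-5-{[(trifluoromethyl)sulfonyl]oxy}-4H-pyran-2-carboxylate | COC(=O)c1cc(=O)c(OS(=O)(=O)C(F)(F)F)co1 | intermediate
11 | [4-(tert-butyldimethylsilyloxy)phenyl]boronic acid | CC(C)(C)[Si](C)(C)Oc1ccc(B(O)O)cc1 | starting material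
12 | methyl 5-[4-(tert-butyldimethylsilyloxy)phenyl]-4-oxo-4H-pyran-2-carboxylate | COC(=O)c1cc(=O)c(-c2ccc(O[Si](C)(C)C(C)(C)C)cc2)co1 | intermediate
13 | 5-[4-(tert-butyldimethylsilyloxy)phenyl]-4-oxo-4H-pyran-2-carboxylic acid | O=C(O)c1cc(=O)c(-c2ccc(O[Si](C)(C)C(C)(C)C)cc2)co1 | intermediate
14 | 5-[4-(tert-butyldimethylsilyloxy)phenyl]-4-oxo-4H-pyran-2-carbonyl chloride (not isolated) | O=C(Cl)c1cc(=O)c(-c2ccc(O[Si](C)(C)C(C)(C)C)cc2)co1 | intermediate
15 | 5-[4-(tert-butyldimethylsilyloxy)phenyl]-2-(diazoacetyl)-4H-pyran-4-one | [N-]=[N+]=CC(=O)c1cc(=O)c(-c2ccc(O[Si](C)(C)C(C)(C)C)cc2)co1 | intermediate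
16 | 5-[4-(tert-butyldimethylsilyloxy)phenyl]-2-(2-oxoethenyl)-4H-pyran-4-one (pyranonylketene, not isolated) | O=C=Cc1cc(=O)c(-c2ccc(O[Si](C)(C)C(C)(C)C)cc2)co1 | intermediate
17 | 4-{5-[4-(tert-butyldimethylsilyloxy)phenyl]-4-oxo-4H-pyran-2-yl}-2-[(2E)-4-(tert-butyldimethylsilyloxy)-3-methylbut-2-en-1-yl]-3-(triisopropylsilyloxy)cyclobut-2-en-1-one (racemic, not isolated) | O=C1C(C/C=C(\C)CO[Si](C)(C)C(C)(C)C)=C(O[Si](C(C)C)(C(C)C)C(C)C)C1c2cc(=O)c(-c3ccc(O[Si](C)(C)C(C)(C)C)cc3)co2 | intermediate
18 | 2-[(2E)-4-(tert-butyldimethylsilyloxy)-3-methylbut-2-en-1-yl]-4-{5-[4-(tert-butyldimethylsilyloxy)phenyl]-4-oxo-4H-pyran-2-yl}-3-(triisopropylsilyloxy)buta-1,3-dien-1-one, pyranonyl cis to the ketene carbon (dienylketene, not isolated) | O=C=C(C/C=C(\C)CO[Si](C)(C)C(C)(C)C)/C(O[Si](C(C)C)(C(C)C)C(C)C)=C\c1cc(=O)c(-c2ccc(O[Si](C)(C)C(C)(C)C)cc2)co1 | intermediate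
19 | 3-[4-(tert-butyldimethylsilyloxy)phenyl]-6-[(2E)-4-(tert-butyldimethylsilyloxy)-3-methylbut-2-en-1-yl]-7-(triisopropylsilyloxy)-4aH-chromene-4,5-dione (racemic keto tautomer, not isolated) | O=C1C(C/C=C(\C)CO[Si](C)(C)C(C)(C)C)=C(O[Si](C(C)C)(C(C)C)C(C)C)C=C2OC=C(c3ccc(O[Si](C)(C)C(C)(C)C)cc3)C(=O)C12 | intermediate
20 | 3-[4-(tert-butyldimethylsilyloxy)phenyl]-6-[(2E)-4-(tert-butyldimethylsilyloxy)-3-methylbut-2-en-1-yl]-5-hydroxy-7-(triisopropylsilyloxy)-4H-chromen-4-one | C/C(=C\Cc1c(O[Si](C(C)C)(C(C)C)C(C)C)cc2occ(-c3ccc(O[Si](C)(C)C(C)(C)C)cc3)c(=O)c2c1O)CO[Si](C)(C)C(C)(C)C | intermediate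
21 | 5,7-dihydroxy-6-[(2E)-4-hydroxy-3-methylbut-2-en-1-yl]-3-(4-hydroxyphenyl)-4H-chromen-4-one | C/C(=C\Cc1c(O)cc2occ(-c3ccc(O)cc3)c(=O)c2c1O)CO | target

## Step count and least certain steps

Total step count: 11. Longest linear sequence: 7 steps (steps 5–11, from 8 to 21). The other branch has 4 steps (steps 1–4, from 1 to 7) before the convergence in step 10.

**Step 10 (key step, proposed new method).** The most likely failure is that the Wolff rearrangement occurs but the sequence stalls. Ketene 16 may be consumed by dimerisation before it meets 7. Alternatively, dienylketene 18 may close onto pyrone C3 too slowly, because that carbon belongs to a cross-conjugated, partly aromatic ring; 17 and 18 would then interconvert and decay under irradiation. Photochemical degradation of the pyrone chromophore could also compete with diazo photolysis.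

Fallback (known chemistry), setting out from 3 and returning at 21:
- Chloride 3 is converted with Bu3SnLi into tributyl[(2E)-4-(tert-butyldimethylsilyloxy)-3-methylbut-2-en-1-yl]stannane F1.
- Commercial genistein is silylated on O7 and O4' (TBSCl, imidazole; the chelated 5-hydroxyl stays free) to 7-(tert-butyldimethylsilyloxy)-3-[4-(tert-butyldimethylsilyloxy)phenyl]-5-hydroxy-4H-chromen-4-one F2.
- Iodination ortho to the free 5-hydroxyl (BnNMe3·ICl2, CaCO3, CH2Cl2/MeOH) gives the 6-iodo compound 7-(tert-butyldimethylsilyloxy)-3-[4-(tert-butyldimethylsilyloxy)phenyl]-5-hydroxy-6-iodo-4H-chromen-4-one F3.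
- Stille coupling of F3 with F1 (Pd(PPh3)4, LiCl, DMF) gives 7-(tert-butyldimethylsilyloxy)-3-[4-(tert-butyldimethylsilyloxy)phenyl]-6-[(2E)-4-(tert-butyldimethylsilyloxy)-3-methylbut-2-en-1-yl]-5-hydroxy-4H-chromen-4-one F4.
- Desilylation of F4 under the conditions of step 11 gives 21.

**Step 9.** The most likely failure is 1,3-dipolar cycloaddition of the diazoalkane across the C2=C3 bond of the pyrone, which the acyl chloride group makes a good dipolarophile. This would compete with C-acylation.

Fallback, setting out from 14 and returning at 15, with no free diazoalkane: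
- Chloride 14 is treated with MeNH(OMe)·HCl and pyridine to give 5-[4-(tert-butyldimethylsilyloxy)phenyl]-N-methoxy-N-methyl-4-oxo-4H-pyran-2-carboxamide F5.
- MeMgBr at −78 °C gives 2-acetyl-5-[4-(tert-butyldimethylsilyloxy)phenyl]-4H-pyran-4-one F6.
- Trifluoroacetylation (LiN(SiMe3)2, CF3CO2CH2CF3, −78 °C) gives 1-{5-[4-(tert-butyldimethylsilyloxy)phenyl]-4-oxo-4H-pyran-2-yl}-4,4,4-trifluorobutane-1,3-dione F7.
- Detrifluoroacetylative diazo transfer (MsN3, Et3N, H2O, MeCN) gives 15.

**Step 4.** The most likely failure is deprotonation of the doubly activated C4 methylene (between alkyne and alkene) by the amide or peroxide base during the slow oxygen transfer. That would isomerise the skipped enyne into conjugated allene and enyne isomers.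

Fallback, setting out from 3 and returning at 6, which generates the ynolate by rearrangement at −78 °C and never passes through the terminal alkyne:
- Chloride 3 is carbonylated (CO, EtOH, PdCl2(PPh3)2, i-Pr2NEt) to ethyl (3E)-5-(tert-butyldimethylsilyloxy)-4-methylpent-3-enoate F8.
- Kowalski ester homologation follows: LiCHBr2 (from CH2Br2 and LiTMP, lithium 2,2,6,6-tetramethylpiperidide) adds to F8 and, after loss of ethoxide, gives (4E)-1,1-dibromo-6-(tert-butyldimethylsilyloxy)-5-methylhex-4-en-2-one F9 as its enolate.
- n-BuLi then effects bromine–lithium exchange and 1,2-shift of the alkyl group to ynolate 6, which is silylated as in step 4.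

**Step 8.** The most likely failure is partial loss of the aryl silyl ether during ester cleavage, which would give mixtures.

Fallback, setting out from 12 and returning at 14, which accepts the loss and restores the group:
- LiOH in THF/H2O cleaves ester and silyl ether to 5-(4-hydroxyphenyl)-4-oxo-4H-pyran-2-carboxylic acid F10.
- TBSCl and imidazole give the silyl ether/silyl ester tert-butyldimethylsilyl 5-[4-(tert-butyldimethylsilyloxy)phenyl]-4-oxo-4H-pyran-2-carboxylate F11.
- Oxalyl chloride with catalytic DMF converts the silyl ester directly into acid chloride 14.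

## Further compounds

F1 | step 10 | tributyl[(2E)-4-(tert-butyldimethylsilyloxy)-3-methylbut-2-en-1-yl]stannane | C/C(=C\C[Sn](CCCC)(CCCC)CCCC)CO[Si](C)(C)C(C)(C)C
F2 | step 10 | 7-(tert-butyldimethylsilyloxy)-3-[4-(tert-butyldimethylsilyloxy)phenyl]-5-hydroxy-4H-chromen-4-one | CC(C)(C)[Si](C)(C)Oc1ccc(-c2coc3cc(O[Si](C)(C)C(C)(C)C)cc(O)c3c2=O)cc1
F3 | step 10 | 7-(tert-butyldimethylsilyloxy)-3-[4-(tert-butyldimethylsilyloxy)phenyl]-5-hydroxy-6-iodo-4H-chromen-4-one | CC(C)(C)[Si](C)(C)Oc1ccc(-c2coc3cc(O[Si](C)(C)C(C)(C)C)c(I)c(O)c3c2=O)cc1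
F4 | step 10 | 7-(tert-butyldimethylsilyloxy)-3-[4-(tert-butyldimethylsilyloxy)phenyl]-6-[(2E)-4-(tert-butyldimethylsilyloxy)-3-methylbut-2-en-1-yl]-5-hydroxy-4H-chromen-4-one | C/C(=C\Cc1c(O[Si](C)(C)C(C)(C)C)cc2occ(-c3ccc(O[Si](C)(C)C(C)(C)C)cc3)c(=O)c2c1O)CO[Si](C)(C)C(C)(C)C
F5 | step 9 | 5-[4-(tert-butyldimethylsilyloxy)phenyl]-N-methoxy-N-methyl-4-oxo-4H-pyran-2-carboxamide | CON(C)C(=O)c1cc(=O)c(-c2ccc(O[Si](C)(C)C(C)(C)C)cc2)co1
F6 | step 9 | 2-acetyl-5-[4-(tert-butyldimethylsilyloxy)phenyl]-4H-pyran-4-one | CC(=O)c1cc(=O)c(-c2ccc(O[Si](C)(C)C(C)(C)C)cc2)co1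
F7 | step 9 | 1-{5-[4-(tert-butyldimethylsilyloxy)phenyl]-4-oxo-4H-pyran-2-yl}-4,4,4-trifluorobutane-1,3-dione | O=C(CC(=O)C(F)(F)F)c1cc(=O)c(-c2ccc(O[Si](C)(C)C(C)(C)C)cc2)co1
F8 | step 4 | ethyl (3E)-5-(tert-butyldimethylsilyloxy)-4-methylpent-3-enoate | CCOC(=O)C/C=C(\C)CO[Si](C)(C)C(C)(C)C
F9 | step 4 | (4E)-1,1-dibromo-6-(tert-butyldimethylsilyloxy)-5-methylhex-4-en-2-one | C/C(=C\CC(=O)C(Br)Br)CO[Si](C)(C)C(C)(C)C
F10 | step 8 | 5-(4-hydroxyphenyl)-4-oxo-4H-pyran-2-carboxylic acid | O=C(O)c1cc(=O)c(-c2ccc(O)cc2)co1
F11 | step 8 | tert-butyldimethylsilyl 5-[4-(tert-butyldimethylsilyloxy)phenyl]-4-oxo-4H-pyran-2-carboxylate | CC(C)(C)[Si](C)(C)OC(=O)c1cc(=O)c(-c2ccc(O[Si](C)(C)C(C)(C)C)cc2)co1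
A1 | alternative 1 | wighteone, 5,7-dihydroxy-3-(4-hydroxyphenyl)-6-(3-methylbut-2-en-1-yl)-4H-chromen-4-one | CC(C)=CCc1c(O)cc2occ(-c3ccc(O)cc3)c(=O)c2c1O
A2 | alternative 1 | (2E)-4-[5,7-dihydroxy-3-(4-hydroxyphenyl)-4-oxo-4H-chromen-6-yl]-2-methylbut-2-enal | C/C(=C\Cc1c(O)cc2occ(-c3ccc(O)cc3)c(=O)c2c1O)C=O
A3 | alternative 2 | 2-[(2E)-4-(tert-butyldimethylsilyloxy)-3-methylbut-2-en-1-yl]benzene-1,3,5-triol | C/C(=C\Cc1c(O)cc(O)cc1O)CO[Si](C)(C)C(C)(C)C
A4 | alternative 2 | 1-{3-[(2E)-4-(tert-butyldimethylsilyloxy)-3-methylbut-2-en-1-yl]-2,4,6-trihydroxyphenyl}-2-(4-hydroxyphenyl)ethan-1-one | C/C(=C\Cc1c(O)cc(O)c(C(=O)Cc2ccc(O)cc2)c1O)CO[Si](C)(C)C(C)(C)C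
A5 | alternative 2 | 8-[(2E)-4-(tert-butyldimethylsilyloxy)-3-methylbut-2-en-1-yl]-5,7-dihydroxy-3-(4-hydroxyphenyl)-4H-chromen-4-one | C/C(=C\Cc1c(O)cc(O)c2c(=O)c(-c3ccc(O)cc3)coc12)CO[Si](C)(C)C(C)(C)C
A6 | alternative 3 | 5-(allyloxy)-7-(methoxymethoxy)-3-[4-(methoxymethoxy)phenyl]-4H-chromen-4-one | C=CCOc1cc(OCOC)cc2occ(-c3ccc(OCOC)cc3)c(=O)c12
A7 | alternative 3 | 6-allyl-5-hydroxy-7-(methoxymethoxy)-3-[4-(methoxymethoxy)phenyl]-4H-chromen-4-one | C=CCc1c(OCOC)cc2occ(-c3ccc(OCOC)cc3)c(=O)c2c1O
A8 | alternative 3 | (2E)-4-{5-hydroxy-7-(methoxymethoxy)-3-[4-(methoxymethoxy)phenyl]-4-oxo-4H-chromen-6-yl}-2-methylbut-2-enal | C/C(=C\Cc1c(OCOC)cc2occ(-c3ccc(OCOC)cc3)c(=O)c2c1O)C=O
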